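**Retrosynthetic overview**
1. Target 28 ⇒ global hydrogenolysis of 27 ⇒ ester bond between cyclobutane mono-acid 24 and tribenzyl (R)-danshensu 26.
2. Cyclobutane 23/24 ⇒ Wolff ring contraction of 2-diazocyclopentanone 20; the shift forms C1–C2 with retention.
3. All-trans cyclopentanone 16/18 ⇒ intramolecular Henry closure of a nitro dialdehyde, then oxidation, denitration and base equilibration.
4. Key C3–C4 bond ⇒ intermolecular enamine-catalysed Michael addition of aldehyde 8 to nitroalkene 10, which sets the catechol-bearing carbon.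
5. 8 from 4-(benzyloxy)benzaldehyde (Wittig, nitromethane Michael, Nef acetalisation, DIBAL-H); 10 by Henry condensation. Ring order: cyclopentane (step 7), then cyclobutane (step 14).

Assumption: sodium danshensu 25 and the benzyl-protected aldehydes 1 and 9 are bought; ring atoms are numbered as in the target (C1 CO2H, C2 4-hydroxyphenyl, C3 ester, C4 catechol). Stereodescriptors in the names were assigned by hand from the SMILES; where they differ, the SMILES is authoritative.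

**Step 1**
Reactants: 1 4-(benzyloxy)benzaldehyde; 2 methyl (triphenyl-λ5-phosphanylidene)acetate
Product: 3 methyl (2E)-3-[4-(benzyloxy)phenyl]prop-2-enoate
Conditions: PhMe, 90 °C
Reagents that add atoms: none
Why: Wittig olefination with a stabilised ylide gives the (E)-cinnamate; no stereocentre is formed.

**Step 2**
Reactants: 3 methyl (2E)-3-[4-(benzyloxy)phenyl]prop-2-enoate; 4 nitromethane
Product: 5 methyl 3-[4-(benzyloxy)phenyl]-4-nitrobutanoate (racemic)
Conditions: MeNO2 (10 equiv), DBU, MeCN, 60 °C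
Reagents that add atoms: none
Why: Base-mediated Michael addition of the nitronate to the cinnamate; the new centre (future C2) may be racemic because it later sits α to an aldehyde and then a ketone and is set thermodynamically in step 9.

**Step 3**
Reactants: 5 methyl 3-[4-(benzyloxy)phenyl]-4-nitrobutanoate
Product: 7 methyl 3-[4-(benzyloxy)phenyl]-4,4-dimethoxybutanoate (racemic), via sodium nitronate 6 (not isolated)
Conditions: NaOMe, MeOH, 0 °C; then added to H2SO4/MeOH, −35 °C → rt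
Reagents that add atoms: methanol CO
Why: Nef reaction run under acetalising conditions turns the primary nitro group into a dimethyl acetal (masked aldehyde) without touching the ester.

**Step 4**
Reactants: 7 methyl 3-[4-(benzyloxy)phenyl]-4,4-dimethoxybutanoate
Product: 8 3-[4-(benzyloxy)phenyl]-4,4-dimethoxybutanal (racemic)
Conditions: DIBAL-H (1.1 equiv), CH2Cl2, −78 °C; MeOH, aq. Rochelle salt
Reagents that add atoms: none
Why: DIBAL-H half-reduction of the methyl ester stops at the aldehyde at −78 °C because the tetrahedral aluminate is stable; the acetal is inert.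

**Step 5**
Reactants: 9 3,4-bis(benzyloxy)benzaldehyde; 4 nitromethane
Product: 10 1,2-bis(benzyloxy)-4-[(E)-2-nitroethenyl]benzene
Conditions: NH4OAc, AcOH, 100 °C
Reagents that add atoms: none
Why: Henry (nitroaldol) condensation with dehydration gives the conjugated (E)-nitroalkene.

**Step 6**
Reactants: 8 3-[4-(benzyloxy)phenyl]-4,4-dimethoxybutanal (1.0 equiv); 10 1,2-bis(benzyloxy)-4-[(E)-2-nitroethenyl]benzene (1.2 equiv)
Product: 11 (2S,3S)-2-{1-[4-(benzyloxy)phenyl]-2,2-dimethoxyethyl}-3-[3,4-bis(benzyloxy)phenyl]-4-nitrobutanal (syn; both epimers at the side-chain benzylic carbon)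
Conditions: (S)-α,α-diphenylprolinol TMS ether (10 mol %), 4-nitrophenol (20 mol %), PhMe, rt
Reagents that add atoms: none
Why: Enamine-catalysed (Hayashi–Jørgensen) intermolecular Michael addition: the enamine of 8, shielded on one face by the CPh2OTMS group, adds to the nitroalkene through a synclinal acyclic transition state to give the syn (2S,3S) adduct, so the catechol-bearing carbon (target C4) is set by the catalyst and is never enolisable afterwards.

**Step 7**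
Reactants: 11 (2S,3S)-2-{1-[4-(benzyloxy)phenyl]-2,2-dimethoxyethyl}-3-[3,4-bis(benzyloxy)phenyl]-4-nitrobutanal
Product: 13 (2S)-2-[3,4-bis(benzyloxy)phenyl]-5-[4-(benzyloxy)phenyl]-4-hydroxy-3-nitrocyclopentane-1-carbaldehyde (diastereomer mixture at C1, C3, C4, C5), via nitro dialdehyde 12 (not isolated)
Conditions: 1 M HCl, THF, 0 °C → rt; then i-Pr2NEt, MeCN, rt
Reagents that add atoms: water O
Why: Acetal hydrolysis followed by intramolecular Henry reaction (5-exo-trig nitroaldol, a formal [3+2]); only the unmasked aldehyde can close a five-membered ring, and the carbinol and nitro centres are removed later.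

**Step 8**
Reactants: 13 (2S)-2-[3,4-bis(benzyloxy)phenyl]-5-[4-(benzyloxy)phenyl]-4-hydroxy-3-nitrocyclopentane-1-carbaldehyde
Product: 14 (2S)-2-[3,4-bis(benzyloxy)phenyl]-5-[4-(benzyloxy)phenyl]-3-nitro-4-oxocyclopentane-1-carbaldehyde (mixture at C1, C3, C5)
Conditions: Dess–Martin periodinane (1.3 equiv), CH2Cl2, 0 °C → rt
Reagents that add atoms: none
Why: Dess–Martin oxidation converts the secondary β-nitro alcohol into the α-nitro ketone and leaves the aldehyde alone.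

**Step 9**
Reactants: 14 (2S)-2-[3,4-bis(benzyloxy)phenyl]-5-[4-(benzyloxy)phenyl]-3-nitro-4-oxocyclopentane-1-carbaldehyde
Product: 16 (1R,2S,5R)-2-[3,4-bis(benzyloxy)phenyl]-5-[4-(benzyloxy)phenyl]-4-oxocyclopentane-1-carbaldehyde (formyl trans to both aryl groups, aryl groups cis), via keto aldehyde epimers 15 (not isolated)
Conditions: n-Bu3SnH (1.3 equiv), AIBN (0.2 equiv), PhMe, 85 °C; then DBU (0.2 equiv), CH2Cl2, rt
Reagents that add atoms: none
Why: Radical denitration (Ono) of the α-nitro ketone, then base epimerisation of the α-formyl and α-keto benzylic centres to the all-trans isomer, which fixes the cis relation of the two aryl carbons relative to the catalyst-set centre.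

**Step 10**
Reactants: 16 (1R,2S,5R)-2-[3,4-bis(benzyloxy)phenyl]-5-[4-(benzyloxy)phenyl]-4-oxocyclopentane-1-carbaldehyde
Product: 17 (1R,2S,5R)-2-[3,4-bis(benzyloxy)phenyl]-5-[4-(benzyloxy)phenyl]-4-oxocyclopentane-1-carboxylic acid
Conditions: NaClO2, NaH2PO4, 2-methyl-2-butene, t-BuOH/THF/H2O, 0 °C → rt
Reagents that add atoms: sodium chlorite [Na+].[O-]Cl=O
Why: Pinnick oxidation of the aldehyde under buffered conditions, with the alkene scavenging HOCl so the electron-rich rings are not chlorinated and the α-centre is not epimerised.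

**Step 11**
Reactants: 17 (1R,2S,5R)-2-[3,4-bis(benzyloxy)phenyl]-5-[4-(benzyloxy)phenyl]-4-oxocyclopentane-1-carboxylic acid
Product: 18 tert-butyl (1R,2S,5R)-2-[3,4-bis(benzyloxy)phenyl]-5-[4-(benzyloxy)phenyl]-4-oxocyclopentane-1-carboxylate
Conditions: tert-butyl 2,2,2-trichloroacetimidate (2.5 equiv), BF3·OEt2 (5 mol %), CH2Cl2/cyclohexane, rt
Reagents that add atoms: tert-butyl 2,2,2-trichloroacetimidate CC(C)(C)OC(=N)C(Cl)(Cl)Cl
Why: Acid-catalysed O-tert-butylation of the acid with the imidate gives an ester that resists alkoxides and is orthogonal to benzyl groups.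

**Step 12**
Reactants: 18 tert-butyl (1R,2S,5R)-2-[3,4-bis(benzyloxy)phenyl]-5-[4-(benzyloxy)phenyl]-4-oxocyclopentane-1-carboxylate
Product: 19 tert-butyl (1R,2S,5R)-2-[3,4-bis(benzyloxy)phenyl]-5-[4-(benzyloxy)phenyl]-3-(hydroxymethylidene)-4-oxocyclopentane-1-carboxylate
Conditions: NaH (2.5 equiv), HCO2Et (5 equiv), THF, 0 °C → rt; AcOH quench
Reagents that add atoms: ethyl formate CCOC=O
Why: Crossed Claisen condensation (formylation) under thermodynamic control occurs at the only α-CH2, because only that product forms a stabilised β-dicarbonyl enolate.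

**Step 13**
Reactants: 19 tert-butyl (1R,2S,5R)-2-[3,4-bis(benzyloxy)phenyl]-5-[4-(benzyloxy)phenyl]-3-(hydroxymethylidene)-4-oxocyclopentane-1-carboxylate
Product: 20 tert-butyl (1R,2S,5R)-2-[3,4-bis(benzyloxy)phenyl]-5-[4-(benzyloxy)phenyl]-3-diazo-4-oxocyclopentane-1-carboxylate
Conditions: p-ABSA (1.3 equiv), Et3N (2.5 equiv), MeCN, 0 °C → rt
Reagents that add atoms: 4-acetamidobenzenesulfonyl azide CC(=O)Nc1ccc(cc1)S(=O)(=O)N=[N+]=[N-]
Why: Regitz deformylative diazo transfer places the diazo group regiospecifically at the formylated carbon; Et3N keeps the α-keto benzylic centre in its trans (thermodynamic) configuration.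

**Step 14**
Reactants: 20 tert-butyl (1R,2S,5R)-2-[3,4-bis(benzyloxy)phenyl]-5-[4-(benzyloxy)phenyl]-3-diazo-4-oxocyclopentane-1-carboxylate
Product: 23 1-benzyl 3-tert-butyl (1R,2R,3S,4S)-2-[4-(benzyloxy)phenyl]-4-[3,4-bis(benzyloxy)phenyl]cyclobutane-1,3-dicarboxylate, via cyclobutyl ketene 21 (not isolated), via kinetic benzyl ester epimers 22 (not isolated)
Conditions: hν (Pyrex, λ > 300 nm), BnOH (10 equiv), THF, 0 °C; then NaH (0.3 equiv), 50 °C
Reagents that add atoms: benzyl alcohol OCc1ccccc1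
Why: Photochemical Wolff rearrangement: loss of N2 with 1,2-shift of the benzylic ring carbon (retention, so the aryl groups stay cis) contracts the ring to a ketene that benzyl alcohol traps, and benzyloxide then epimerises the new α-centre to the all-trans ester (thermodynamic control; the tert-butyl ester is inert).

**Step 15**
Reactants: 23 1-benzyl 3-tert-butyl (1R,2R,3S,4S)-2-[4-(benzyloxy)phenyl]-4-[3,4-bis(benzyloxy)phenyl]cyclobutane-1,3-dicarboxylate
Product: 24 (1S,2R,3R,4S)-3-[(benzyloxy)carbonyl]-2-[3,4-bis(benzyloxy)phenyl]-4-[4-(benzyloxy)phenyl]cyclobutane-1-carboxylic acid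
Conditions: TFA/CH2Cl2 (1:3), 0 °C → rt
Reagents that add atoms: none
Why: Acidolysis (E1) removes only the tert-butyl ester; the benzyl ester and benzyl ethers survive and no stereocentre is touched.

**Step 16**
Reactants: 25 sodium (2R)-3-(3,4-dihydroxyphenyl)-2-hydroxypropanoate (sodium danshensu)
Product: 26 benzyl (2R)-3-[3,4-bis(benzyloxy)phenyl]-2-hydroxypropanoate
Conditions: BnBr (3.3 equiv), K2CO3 (3 equiv), DMF, rt, N2
Reagents that add atoms: benzyl bromide BrCc1ccccc1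
Why: Williamson-type O-alkylation of the carboxylate and the two phenoxides; the secondary alcohol is not deprotonated by carbonate and the stereocentre is untouched.

**Step 17**
Reactants: 24 (1S,2R,3R,4S)-3-[(benzyloxy)carbonyl]-2-[3,4-bis(benzyloxy)phenyl]-4-[4-(benzyloxy)phenyl]cyclobutane-1-carboxylic acid; 26 benzyl (2R)-3-[3,4-bis(benzyloxy)phenyl]-2-hydroxypropanoate
Product: 27 1-benzyl 3-{(2R)-1-(benzyloxy)-3-[3,4-bis(benzyloxy)phenyl]-1-oxopropan-2-yl} (1R,2R,3S,4S)-2-[4-(benzyloxy)phenyl]-4-[3,4-bis(benzyloxy)phenyl]cyclobutane-1,3-dicarboxylate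
Conditions: DIC (1.5 equiv), DMAP (0.5 equiv), CH2Cl2, 0 °C → rt
Reagents that add atoms: none
Why: Steglich esterification with retention at the alcohol carbon; the acid α-centre is already in its thermodynamic configuration, so transient ketene or acylpyridinium formation cannot change it.

**Step 18**
Reactants: 27 the heptabenzyl-protected target
Product: 28 (1R,2R,3S,4S)-3-({[(1R)-1-carboxy-2-(3,4-dihydroxyphenyl)ethyl]oxy}carbonyl)-4-(3,4-dihydroxyphenyl)-2-(4-hydroxyphenyl)cyclobutane-1-carboxylic acid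
Conditions: H2 (1 atm), 10 % Pd/C, THF/MeOH, rt
Reagents that add atoms: none
Why: Hydrogenolysis cleaves the five benzyl ethers and two benzyl esters under neutral conditions; the non-benzylic secondary ester and the cyclobutane are untouched.

**Compound list**
1 | 4-(benzyloxy)benzaldehyde | O=Cc1ccc(OCc2ccccc2)cc1 | starting material
2 | methyl (triphenyl-λ5-phosphanylidene)acetate | COC(=O)C=P(c1ccccc1)(c1ccccc1)c1ccccc1 | starting material
3 | methyl (2E)-3-[4-(benzyloxy)phenyl]prop-2-enoate | COC(=O)/C=C/c1ccc(OCc2ccccc2)cc1 | intermediate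
4 | nitromethane | C[N+](=O)[O-] | starting material
5 | methyl 3-[4-(benzyloxy)phenyl]-4-nitrobutanoate (racemic) | COC(=O)CC(C[N+](=O)[O-])c1ccc(OCc2ccccc2)cc1 | intermediate
6 | sodium nitronate of 5 | COC(=O)CC(C=[N+]([O-])[O-])c1ccc(OCc2ccccc2)cc1.[Na+] | intermediate
7 | methyl 3-[4-(benzyloxy)phenyl]-4,4-dimethoxybutanoate (racemic) | COC(=O)CC(C(OC)OC)c1ccc(OCc2ccccc2)cc1 | intermediate
8 | 3-[4-(benzyloxy)phenyl]-4,4-dimethoxybutanal (racemic) | O=CCC(C(OC)OC)c1ccc(OCc2ccccc2)cc1 | intermediate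
9 | 3,4-bis(benzyloxy)benzaldehyde | O=Cc1ccc(OCc2ccccc2)c(OCc2ccccc2)c1 | starting material
10 | 1,2-bis(benzyloxy)-4-[(E)-2-nitroethenyl]benzene | [O-][N+](=O)/C=C/c1ccc(OCc2ccccc2)c(OCc2ccccc2)c1 | intermediate
11 | (2S,3S)-2-{1-[4-(benzyloxy)phenyl]-2,2-dimethoxyethyl}-3-[3,4-bis(benzyloxy)phenyl]-4-nitrobutanal (side-chain epimers) | O=C[C@@H]([C@H](C[N+](=O)[O-])c1ccc(OCc2ccccc2)c(OCc2ccccc2)c1)C(c1ccc(OCc2ccccc2)cc1)C(OC)OC | intermediate
12 | (3S)-2-[4-(benzyloxy)phenyl]-3-{(1S)-1-[3,4-bis(benzyloxy)phenyl]-2-nitroethyl}butanedial (C2 epimers) | O=C[C@@H]([C@H](C[N+](=O)[O-])c1ccc(OCc2ccccc2)c(OCc2ccccc2)c1)C(C=O)c1ccc(OCc2ccccc2)cc1 | intermediate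
13 | (2S)-2-[3,4-bis(benzyloxy)phenyl]-5-[4-(benzyloxy)phenyl]-4-hydroxy-3-nitrocyclopentane-1-carbaldehyde (mixture at C1, C3, C4, C5) | O=CC1[C@@H](c2ccc(OCc3ccccc3)c(OCc3ccccc3)c2)C([N+](=O)[O-])C(O)C1c1ccc(OCc2ccccc2)cc1 | intermediate
14 | (2S)-2-[3,4-bis(benzyloxy)phenyl]-5-[4-(benzyloxy)phenyl]-3-nitro-4-oxocyclopentane-1-carbaldehyde (mixture at C1, C3, C5) | O=CC1[C@@H](c2ccc(OCc3ccccc3)c(OCc3ccccc3)c2)C([N+](=O)[O-])C(=O)C1c1ccc(OCc2ccccc2)cc1 | intermediate
15 | (2S)-2-[3,4-bis(benzyloxy)phenyl]-5-[4-(benzyloxy)phenyl]-4-oxocyclopentane-1-carbaldehyde (C1/C5 epimers) | O=CC1[C@@H](c2ccc(OCc3ccccc3)c(OCc3ccccc3)c2)CC(=O)C1c1ccc(OCc2ccccc2)cc1 | intermediate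
16 | (1R,2S,5R)-2-[3,4-bis(benzyloxy)phenyl]-5-[4-(benzyloxy)phenyl]-4-oxocyclopentane-1-carbaldehyde | O=C[C@@H]1[C@@H](c2ccc(OCc3ccccc3)c(OCc3ccccc3)c2)CC(=O)[C@H]1c1ccc(OCc2ccccc2)cc1 | intermediate
17 | (1R,2S,5R)-2-[3,4-bis(benzyloxy)phenyl]-5-[4-(benzyloxy)phenyl]-4-oxocyclopentane-1-carboxylic acid | OC(=O)[C@@H]1[C@@H](c2ccc(OCc3ccccc3)c(OCc3ccccc3)c2)CC(=O)[C@H]1c1ccc(OCc2ccccc2)cc1 | intermediate
18 | tert-butyl (1R,2S,5R)-2-[3,4-bis(benzyloxy)phenyl]-5-[4-(benzyloxy)phenyl]-4-oxocyclopentane-1-carboxylate | CC(C)(C)OC(=O)[C@@H]1[C@@H](c2ccc(OCc3ccccc3)c(OCc3ccccc3)c2)CC(=O)[C@H]1c1ccc(OCc2ccccc2)cc1 | intermediate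
19 | tert-butyl (1R,2S,5R)-2-[3,4-bis(benzyloxy)phenyl]-5-[4-(benzyloxy)phenyl]-3-(hydroxymethylidene)-4-oxocyclopentane-1-carboxylate | CC(C)(C)OC(=O)[C@@H]1[C@@H](c2ccc(OCc3ccccc3)c(OCc3ccccc3)c2)C(=CO)C(=O)[C@H]1c1ccc(OCc2ccccc2)cc1 | intermediate
20 | tert-butyl (1R,2S,5R)-2-[3,4-bis(benzyloxy)phenyl]-5-[4-(benzyloxy)phenyl]-3-diazo-4-oxocyclopentane-1-carboxylate | CC(C)(C)OC(=O)[C@@H]1[C@@H](c2ccc(OCc3ccccc3)c(OCc3ccccc3)c2)C(=[N+]=[N-])C(=O)[C@H]1c1ccc(OCc2ccccc2)cc1 | intermediate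
21 | tert-butyl 2-[3,4-bis(benzyloxy)phenyl]-4-[4-(benzyloxy)phenyl]-3-(oxomethylidene)cyclobutane-1-carboxylate (aryl groups cis, ester trans to both) | O=C=C1[C@@H](c2ccc(OCc3ccccc3)cc2)[C@H](C(=O)OC(C)(C)C)[C@H]1c1ccc(OCc2ccccc2)c(OCc2ccccc2)c1 | intermediate
22 | 1-benzyl 3-tert-butyl 2-[4-(benzyloxy)phenyl]-4-[3,4-bis(benzyloxy)phenyl]cyclobutane-1,3-dicarboxylate (C1 epimers, mainly benzyl ester cis to the aryl groups) | O=C(OCc1ccccc1)C1[C@@H](c2ccc(OCc3ccccc3)cc2)[C@H](C(=O)OC(C)(C)C)[C@H]1c1ccc(OCc2ccccc2)c(OCc2ccccc2)c1 | intermediate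
23 | 1-benzyl 3-tert-butyl (1R,2R,3S,4S)-2-[4-(benzyloxy)phenyl]-4-[3,4-bis(benzyloxy)phenyl]cyclobutane-1,3-dicarboxylate | O=C(OCc1ccccc1)[C@@H]1[C@@H](c2ccc(OCc3ccccc3)cc2)[C@H](C(=O)OC(C)(C)C)[C@H]1c1ccc(OCc2ccccc2)c(OCc2ccccc2)c1 | intermediate
24 | (1S,2R,3R,4S)-3-[(benzyloxy)carbonyl]-2-[3,4-bis(benzyloxy)phenyl]-4-[4-(benzyloxy)phenyl]cyclobutane-1-carboxylic acid | O=C(OCc1ccccc1)[C@@H]1[C@@H](c2ccc(OCc3ccccc3)cc2)[C@H](C(=O)O)[C@H]1c1ccc(OCc2ccccc2)c(OCc2ccccc2)c1 | intermediate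
25 | sodium (2R)-3-(3,4-dihydroxyphenyl)-2-hydroxypropanoate | O[C@H](Cc1ccc(O)c(O)c1)C(=O)[O-].[Na+] | starting material
26 | benzyl (2R)-3-[3,4-bis(benzyloxy)phenyl]-2-hydroxypropanoate | O[C@H](Cc1ccc(OCc2ccccc2)c(OCc2ccccc2)c1)C(=O)OCc1ccccc1 | intermediate
27 | 1-benzyl 3-{(2R)-1-(benzyloxy)-3-[3,4-bis(benzyloxy)phenyl]-1-oxopropan-2-yl} (1R,2R,3S,4S)-2-[4-(benzyloxy)phenyl]-4-[3,4-bis(benzyloxy)phenyl]cyclobutane-1,3-dicarboxylate | O=C(OCc1ccccc1)[C@@H]1[C@@H](c2ccc(OCc3ccccc3)cc2)[C@H](C(=O)O[C@H](Cc2ccc(OCc3ccccc3)c(OCc3ccccc3)c2)C(=O)OCc2ccccc2)[C@H]1c1ccc(OCc2ccccc2)c(OCc2ccccc2)c1 | intermediate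
28 | (1R,2R,3S,4S)-3-({[(1R)-1-carboxy-2-(3,4-dihydroxyphenyl)ethyl]oxy}carbonyl)-4-(3,4-dihydroxyphenyl)-2-(4-hydroxyphenyl)cyclobutane-1-carboxylic acid | O=C(O)[C@@H]1[C@@H](c2ccc(O)cc2)[C@H](C(=O)O[C@H](Cc2ccc(O)c(O)c2)C(=O)O)[C@H]1c1ccc(O)c(O)c1 | target

**Totals**
Total step count: 18. Longest linear sequence: 16 steps (1, 2, 3, 4, 6, 7, 8, 9, 10, 11, 12, 13, 14, 15, 17, 18).

**Three steps most likely to fail**

Step 7 (acetal hydrolysis and Henry closure). The free 1,4-dialdehyde 12 can dehydrate to a furan or oligomerise before it cyclises. The fallback sets out from 11 and comes back at 14. NaBH4 in MeOH at 0 °C reduces the aldehyde of 11 to (2S,3S)-2-{1-[4-(benzyloxy)phenyl]-2,2-dimethoxyethyl}-3-[3,4-bis(benzyloxy)phenyl]-4-nitrobutan-1-ol F1. Aqueous HCl in THF then unmasks the acetal, which is trapped at once by the new hydroxyl as the lactol (4S)-3-[4-(benzyloxy)phenyl]-4-{(1S)-1-[3,4-bis(benzyloxy)phenyl]-2-nitroethyl}oxolan-2-ol F2, so no dialdehyde ever exists. DBU in MeCN opens the lactol and closes the nitroaldol to (3S,4S)-3-[3,4-bis(benzyloxy)phenyl]-5-[4-(benzyloxy)phenyl]-4-(hydroxymethyl)-2-nitrocyclopentan-1-ol F3. Dess–Martin periodinane (2.6 equiv) oxidises both alcohols and gives 14, which goes on to the equilibration of step 9 as before.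

Step 14 (Wolff ring contraction to a tetrasubstituted cyclobutane). The carbene may insert into O–H or undergo a 1,2-H shift instead of rearranging. The fallback sets out from 19 and comes back at 23, replacing the carbene by a cationic semipinacol shift. Deformylative nitrosation of 19 (NaNO2, AcOH, 0 °C) gives tert-butyl (1R,2S,5R)-2-[3,4-bis(benzyloxy)phenyl]-5-[4-(benzyloxy)phenyl]-3-(hydroxyimino)-4-oxocyclopentane-1-carboxylate F4. NaBH4/NiCl2·6H2O in MeOH reduces the oxime and the ketone to tert-butyl (1R,2S,5R)-3-amino-2-[3,4-bis(benzyloxy)phenyl]-5-[4-(benzyloxy)phenyl]-4-hydroxycyclopentane-1-carboxylate F5. Diazotisation (NaNO2, aqueous AcOH, 0 °C) triggers a Tiffeneau–Demjanov-type ring contraction in which the benzylic ring carbon migrates with retention, giving tert-butyl 2-[3,4-bis(benzyloxy)phenyl]-4-[4-(benzyloxy)phenyl]-3-formylcyclobutane-1-carboxylate F6. Pinnick oxidation gives 3-(tert-butoxycarbonyl)-2-[4-(benzyloxy)phenyl]-4-[3,4-bis(benzyloxy)phenyl]cyclobutane-1-carboxylic acid F7. BnBr/K2CO3 in DMF converts this into the epimer mixture 22, and BnONa in BnOH/THF at 50 °C equilibrates it to 23.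

Step 17 (acylation of a hindered α-hydroxy ester by an acid flanked by two aryl-bearing carbons). N-acylurea formation may outrun ester formation. The fallback sets out from 24 and comes back at 27, activating the alcohol instead of the acid. Purchased L-DOPA is diazotised (NaNO2, aqueous H2SO4, 0 °C, net retention) to (2S)-3-(3,4-dihydroxyphenyl)-2-hydroxypropanoic acid F8. BnBr/K2CO3 in DMF gives benzyl (2S)-3-[3,4-bis(benzyloxy)phenyl]-2-hydroxypropanoate F9. Mitsunobu coupling of 24 with F9 (PPh3, DIAD, THF, 0 °C) proceeds by SN2 attack of the carboxylate with inversion and delivers the (R)-ester 27.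

**Further compounds**
F1 | step 7 | (2S,3S)-2-{1-[4-(benzyloxy)phenyl]-2,2-dimethoxyethyl}-3-[3,4-bis(benzyloxy)phenyl]-4-nitrobutan-1-ol | OC[C@@H]([C@H](C[N+](=O)[O-])c1ccc(OCc2ccccc2)c(OCc2ccccc2)c1)C(c1ccc(OCc2ccccc2)cc1)C(OC)OC
F2 | step 7 | (4S)-3-[4-(benzyloxy)phenyl]-4-{(1S)-1-[3,4-bis(benzyloxy)phenyl]-2-nitroethyl}oxolan-2-ol | OC1OC[C@@H]([C@H](C[N+](=O)[O-])c2ccc(OCc3ccccc3)c(OCc3ccccc3)c2)C1c1ccc(OCc2ccccc2)cc1
F3 | step 7 | (3S,4S)-3-[3,4-bis(benzyloxy)phenyl]-5-[4-(benzyloxy)phenyl]-4-(hydroxymethyl)-2-nitrocyclopentan-1-ol | OC[C@H]1[C@@H](c2ccc(OCc3ccccc3)c(OCc3ccccc3)c2)C([N+](=O)[O-])C(O)C1c1ccc(OCc2ccccc2)cc1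
F4 | step 14 | tert-butyl (1R,2S,5R)-2-[3,4-bis(benzyloxy)phenyl]-5-[4-(benzyloxy)phenyl]-3-(hydroxyimino)-4-oxocyclopentane-1-carboxylate | CC(C)(C)OC(=O)[C@@H]1[C@@H](c2ccc(OCc3ccccc3)c(OCc3ccccc3)c2)C(=NO)C(=O)[C@H]1c1ccc(OCc2ccccc2)cc1
F5 | step 14 | tert-butyl (1R,2S,5R)-3-amino-2-[3,4-bis(benzyloxy)phenyl]-5-[4-(benzyloxy)phenyl]-4-hydroxycyclopentane-1-carboxylate | CC(C)(C)OC(=O)[C@@H]1[C@@H](c2ccc(OCc3ccccc3)c(OCc3ccccc3)c2)C(N)C(O)[C@H]1c1ccc(OCc2ccccc2)cc1
F6 | step 14 | tert-butyl 2-[3,4-bis(benzyloxy)phenyl]-4-[4-(benzyloxy)phenyl]-3-formylcyclobutane-1-carboxylate | O=CC1[C@@H](c2ccc(OCc3ccccc3)cc2)[C@H](C(=O)OC(C)(C)C)[C@H]1c1ccc(OCc2ccccc2)c(OCc2ccccc2)c1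
F7 | step 14 | 3-(tert-butoxycarbonyl)-2-[4-(benzyloxy)phenyl]-4-[3,4-bis(benzyloxy)phenyl]cyclobutane-1-carboxylic acid | OC(=O)C1[C@@H](c2ccc(OCc3ccccc3)cc2)[C@H](C(=O)OC(C)(C)C)[C@H]1c1ccc(OCc2ccccc2)c(OCc2ccccc2)c1
F8 | step 17 | (2S)-3-(3,4-dihydroxyphenyl)-2-hydroxypropanoic acid | O[C@@H](Cc1ccc(O)c(O)c1)C(=O)O
F9 | step 17 | benzyl (2S)-3-[3,4-bis(benzyloxy)phenyl]-2-hydroxypropanoate | O[C@@H](Cc1ccc(OCc2ccccc2)c(OCc2ccccc2)c1)C(=O)OCc1ccccc1
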